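Atoms carry gibberellane numbers; α is the face of C19/C20, β the face of C18.

Rings C and D form a bicyclo[3.2.1]octane: C8, C14, C13, C16 and C15 are the five carbons of a cyclopentadiene, the bridge C9–C11–C12 is a 2-oxyallyl unit, and C10–C5–C6 is a three-atom tether between them.
Cuts: C16=C17 (methylenation); C8–C9 and C12–C13 together (intramolecular (4+3), opening rings B and C); C6–C8 (cyclopentadienide on a C6 triflate); C9–C10 (aldol); C4–C18 (methylation); C5–C6 (homologation); C4–C5 and C1–C10 (Diels–Alder).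
Forward: ring A, then the C10 and C4 quaternary centres, the 19,20-lactone (through a 7,20-lactone relay), the diol and the diene; rings B and C close in one step; ring D is finished by hydroboration, oxidation and Wittig reaction.
Stereochemistry: C5 from an oxazolidinone-controlled Diels–Alder; C10 and C4 by attack anti to the C5 arm; C2/C3 by exo osmylation of the bridged lactone; C6 by enolate hydroxylation then SN2 inversion; C8, C9 and C13 in the cycloaddition.
Spectator changes: the leaving group on C9 is a tosylate (regiodefined from the aldol oxygen, no acidic α-hydrogen), and C7 stays a methyl ester (it activates the C6 displacement; Et3N does not ionise C6–H).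

Key step: step 21

Assumption: C9 is carried from step 7 to step 20 as an epimer mixture and C16 in 35 and 36 is unassigned, since both centres become trigonal later; 28–30 are drawn as the 1-alkylcyclopenta-1,3-diene tautomer, which equilibrates with the 2-alkyl isomer by 1,5-hydrogen shift.

Step 1
Reactants: 1 (R)-4-benzyl-1,3-oxazolidin-2-one; 2 ethyl (2E)-4-chloro-4-oxobut-2-enoate
Product: 3 (R)-4-benzyl-3-[(2E)-4-ethoxy-4-oxobut-2-enoyl]-1,3-oxazolidin-2-one
Conditions: n-BuLi, THF, −78 °C; then 2, −78 → 0 °C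
Reagents that add atoms: none
Why: N-acylation of the lithiated oxazolidinone by an acid chloride is the standard route to such imides and leaves the E alkene untouched.

Step 2
Reactants: 4 (2E)-penta-2,4-dien-1-ol
Product: 5 tert-butyl(dimethyl)[(2E)-penta-2,4-dien-1-yloxy]silane
Conditions: t-BuMe2SiCl, imidazole, CH2Cl2, 0 °C → rt
Reagents that add atoms: tert-butyl(chloro)dimethylsilane CC(C)(C)[Si](C)(C)Cl
Why: Silylation of a primary allylic alcohol keeps the diene free of acidic hydrogen for the Lewis-acid step.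

Step 3
Reactants: 3 dienophile imide; 5 silyloxy diene
Product: 6 ring A imide (C2=C3; 4α-CH2OSiMe2t-Bu; 5α-acyl oxazolidinone; 10β-CO2Et)
Conditions: Et2AlCl (1.4 equiv), CH2Cl2, −78 °C
Reagents that add atoms: none
Why: Diels–Alder reaction of the Et2AlCl-chelated s-cis acyl oxazolidinone, in which the diene adds to the C5 face remote from the benzyl group (sets C5) and its substituted terminus C4 bonds next to the imide carbonyl (ortho, endo); C4 and C10 are re-set in steps 11 and 7.

Step 4
Reactants: 6 ring A imide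
Product: 7 ring A acid (5α-CO2H)
Conditions: LiOH, H2O2 (30%), THF–H2O, 0 °C; then Na2SO3; HCl to pH 3
Reagents that add atoms: hydrogen peroxide OO
Why: Hydroperoxide cleaves the exocyclic imide carbonyl selectively (acyl substitution), freeing the acid without touching the ethyl ester or C5.

Step 5
Reactants: 7 ring A acid
Product: 9 diazo ketone (5α-C(=O)CHN2), via acid chloride 8 (not isolated)
Conditions: 1-chloro-N,N,2-trimethylprop-1-en-1-amine, CH2Cl2, 0 °C; then CH2N2 (3 equiv), Et2O, 0 °C
Reagents that add atoms: diazomethane C=[N+]=[N-]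
Why: First half of the Arndt–Eistert homologation; the acid chloride is made under neutral conditions that spare the silyl ether and then acylates diazomethane.

Step 6
Reactants: 9 diazo ketone
Product: 11 homologated acid (5α-CH2CO2H), via ketene 10 (not isolated)
Conditions: AgO2CPh (0.1 equiv), Et3N, THF–H2O (9:1), rt, dark
Reagents that add atoms: water O
Why: Wolff rearrangement with retention at the migrating C5, the ketene being captured by water to give the C6–C7 acetic acid arm.

Step 7
Reactants: 11 homologated acid; 12 (2S)-2-[(tert-butyldimethylsilyl)oxy]propanal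
Product: 14 tosylate acid (C10 quaternary; 10α-CO2Et; 10β-CH(OTs)CH(OSiMe2t-Bu)CH3), via aldolate 13 (not isolated)
Conditions: LiN(i-Pr)2 (2.3 equiv), THF, −78 °C; 12, −78 °C; then 4-MeC6H4SO2Cl (3 equiv), −78 → 0 °C; aq. NaHCO3
Reagents that add atoms: 4-methylbenzenesulfonyl chloride Cc1ccc(cc1)S(Cl)(=O)=O
Why: Aldol addition of the ester enolate (the carboxylate is a bystander as its lithium salt) from the β face, anti to the α arms on C5 and C4, sets C10 with C9 β and C20 α; the aldolate is trapped as the tosylate before it can lactonise or revert.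

Step 8
Reactants: 14 tosylate acid
Product: 16 7,20-lactone (C7(=O)–O–C20 cis-fused at C5–C10), via hydroxy acid 15 (not isolated)
Conditions: LiBH4, MeOH (1 equiv), THF, 0 → 45 °C; 1 M HCl to pH 3; PPTS (cat.), PhMe, 50 °C
Reagents that add atoms: none
Why: LiBH4 reduces the ester but not the lithium carboxylate, and the C20 alcohol then closes the six-membered 7,20-lactone (lactonisation), which masks C20–OH and C7 for the next four steps.

Step 9
Reactants: 16 7,20-lactone
Product: 17 C19 alcohol (4α-CH2OH)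
Conditions: HF·pyridine, pyridine, THF, 0 °C
Reagents that add atoms: none
Why: Acidic fluoride desilylation removes the primary silyl ether much faster than the hindered secondary one at C11.

Step 10
Reactants: 17 C19 alcohol
Product: 18 C19 aldehyde (4α-CHO)
Conditions: DMP (1,1,1-triacetoxy-1,1-dihydro-1,2-benziodoxol-3(1H)-one), NaHCO3, CH2Cl2, 0 °C → rt
Reagents that add atoms: none
Why: Periodinane oxidation of a primary alcohol to the aldehyde under buffered conditions.

Step 11
Reactants: 18 C19 aldehyde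
Product: 19 4β-methyl aldehyde (4α-CHO; 4β-CH3)
Conditions: KN(SiMe3)2 (1.05 equiv), THF, −78 °C; MeI, −78 → −20 °C
Reagents that add atoms: iodomethane CI
Why: α-Alkylation of the aldehyde dienolate at C4, where MeI enters on the convex β face, anti to the lactone ring fused at C5–C10, giving C18 β and C19 α.

Step 12
Reactants: 19 4β-methyl aldehyde
Product: 20 C19 acid (4α-CO2H)
Conditions: NaClO2, NaH2PO4, 2-methylbut-2-ene, t-BuOH–H2O, 0 °C → rt
Reagents that add atoms: sodium chlorite [Na+].[O-]Cl=O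
Why: Pinnick oxidation of the hindered aldehyde, the scavenger protecting the ring alkene from hypochlorite.

Step 13
Reactants: 20 C19 acid
Product: 22 19,20-lactone (C19(=O)–O–C20; C2=C3; 5α-CH2CO2Me), via hydroxy acid 21 (not isolated)
Conditions: NaOMe (2.2 equiv), MeOH, 0 °C → rt; AcOH; then N-ethyl-N′-(3-dimethylaminopropyl)carbodiimide hydrochloride, DMAP, CH2Cl2, rt
Reagents that add atoms: sodium methoxide [Na+].[O-]C
Why: Methanolysis opens the 7,20-lactone to the methyl ester, and the freed C20–OH then lactonises (carbodiimide, Steglich-type) with the only free acid, C19, the two groups being held 1,3-diaxial because the other chair would put C18, C9 and C6 axial.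

Step 14
Reactants: 22 19,20-lactone
Product: 23 2β,3β-diol
Conditions: OsO4 (0.05 equiv), N-methylmorpholine N-oxide, acetone–H2O, rt
Reagents that add atoms: osmium tetroxide O=[Os](=O)(=O)=O; N-methylmorpholine N-oxide C[N+]1([O-])CCOCC1; water O
Why: Catalytic syn-dihydroxylation on the exo (β) face of the bicyclo[3.3.1] lactone, the α face being covered by the C19–O–C20 bridge, sets C2 and C3.

Step 15
Reactants: 23 2β,3β-diol
Product: 24 2β,3β-acetonide
Conditions: 2,2-dimethoxypropane, PPTS, acetone, rt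
Reagents that add atoms: 2,2-dimethoxypropane COC(C)(C)OC
Why: Acetal exchange protects the cis-diol as its acetonide.

Step 16
Reactants: 24 2β,3β-acetonide
Product: 25 C6 hydroxy ester
Conditions: KN(SiMe3)2 (1.2 equiv), THF, −78 °C; 3-phenyl-2-(phenylsulfonyl)oxaziridine, −78 °C; aq. NH4Cl
Reagents that add atoms: 3-phenyl-2-(phenylsulfonyl)oxaziridine O=S(=O)(c1ccccc1)N1OC1c1ccccc1
Why: Enolate hydroxylation by the N-sulfonyloxaziridine; with H5 in the enolate plane, the oxidant should reach C6 from the C4 flank (methyl, flat lactone carbonyl) and not the C10 flank (branched C9 chain), setting C6 so that inversion gives the natural configuration.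

Step 17
Reactants: 25 C6 hydroxy ester
Product: 26 C6 triflate
Conditions: (CF3SO2)2O, 2,6-lutidine, CH2Cl2, −78 °C
Reagents that add atoms: trifluoromethanesulfonic anhydride O=S(=O)(OS(=O)(=O)C(F)(F)F)C(F)(F)F
Why: O-Sulfonylation of the α-hydroxy ester gives the α-triflyloxy ester with C6 unchanged.

Step 18
Reactants: 26 C6 triflate; 27 sodium cyclopentadienide (THF solution)
Product: 28 cyclopentadienyl ester (C6 bears H, CO2Me and cyclopenta-1,3-dien-1-yl)
Conditions: NaC5H5 (3 equiv), THF, −78 → −20 °C; aq. NH4Cl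
Reagents that add atoms: none
Why: SN2 alkylation of cyclopentadienide by the α-triflyloxy ester, the carbonyl accelerating substitution at the hindered carbon, with inversion at C6 and the nucleophile passing over H5.

Step 19
Reactants: 28 cyclopentadienyl ester
Product: 29 C11 alcohol
Conditions: HF·pyridine, pyridine, THF, 0 °C → rt
Reagents that add atoms: none
Why: Buffered acidic fluoride desilylation, so that no C11 alkoxide forms to displace the C9 tosylate, and the bulky diene should resist dimerisation.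

Step 20
Reactants: 29 C11 alcohol
Product: 30 α-tosyloxy methyl ketone (cycloaddition precursor)
Conditions: DMP, NaHCO3, CH2Cl2, 0 °C
Reagents that add atoms: none
Why: Periodinane oxidation of the secondary alcohol gives the α-sulfonyloxy ketone without touching the diene.

Step 21
Reactants: 30 α-tosyloxy methyl ketone
Product: 32 11-oxo-15-ene pentacycle, via oxyallyl cation 31 (not isolated)
Conditions: Et3N (3 equiv), CF3CH2OH (0.01 M), 0 °C → rt
Reagents that add atoms: none
Why: Et3N enolises the methyl ketone toward C12 and, in ionising CF3CH2OH, tosylate leaves C9 to give the 2-oxyallyl cation 31 (C9–C11–C12), which adds across the termini C8 and C13 of the 1-substituted cyclopentadiene; the closest known reactions are the intramolecular (4+3) cycloadditions of α-halo and α-sulfonyloxy ketones with furans and butadienes on three-atom tethers, and the intermolecular additions to cyclopentadiene. Ring B closes by 5-exo attack of C8 on C9 through the tether C10–C5–C6, and ring C (C8–C9–C11–C12–C13–C14) closes when C12 bonds to C13 within the seven-membered perimeter, leaving C15=C16. At C9, the cation should carry C10 syn to the oxyanion and, on the short tether, the C9–C10 bond must point back over C6, which places C10 axial on the new cyclohexanone (H9 cis to H5, C11 on the C20 face); this centre stays correctable through the C11 enolate. C8 and C13 form together by suprafacial addition to one diene face, chosen by the C6 stereocentre through the rotamer that turns the flat C15–H toward the ester and the C14 methylene toward H6; this facial choice is the least secured element. The trans A/B junction is already fixed by the diequatorial C5 and C10 arms on the lactone-locked chair, and only the 1-alkyl diene tautomer can reach the cation for five-membered ring closure.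

Step 22
Reactants: 32 11-oxo-15-ene pentacycle
Product: 33 C11 tosylhydrazone
Conditions: 4-MeC6H4SO2NHNH2, EtOH, 60 °C
Reagents that add atoms: 4-methylbenzenesulfonohydrazide Cc1ccc(cc1)S(=O)(=O)NN
Why: Hydrazone condensation at the only ketone prepares C11 for reductive removal.

Step 23
Reactants: 33 C11 tosylhydrazone
Product: 34 11-deoxo 15-ene
Conditions: catecholborane, CHCl3, 0 °C; then NaOAc·3H2O, reflux
Reagents that add atoms: none
Why: Tosylhydrazone reduction with catecholborane, followed by loss of sulfinate and N2, turns C=O into CH2 without moving the isolated alkene or touching lactone and ester.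

Step 24
Reactants: 34 11-deoxo 15-ene
Product: 36 C16 alcohol, via alkylborane 35 (not isolated)
Conditions: BH3·THF (1.2 equiv), THF, 0 °C; then NaBO3·4H2O, H2O, rt
Reagents that add atoms: sodium perborate [Na+].[Na+].O[B-]1(O)OO[B-](O)(O)OO1
Why: Hydroboration–oxidation places boron on C16, away from the quaternary C8, from the less hindered face (the C16 configuration is immaterial).

Step 25
Reactants: 36 C16 alcohol
Product: 37 16-oxo-17-nor ketone
Conditions: DMP, NaHCO3, CH2Cl2, rt
Reagents that add atoms: none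
Why: Periodinane oxidation of the secondary alcohol to the ring D cyclopentanone.

Step 26
Reactants: 37 16-oxo-17-nor ketone
Product: 38 16-methylene methyl ester acetonide
Conditions: Ph3PCH3Br, KOt-Bu, THF, 0 °C → rt
Reagents that add atoms: methyltriphenylphosphonium bromide C[P+](c1ccccc1)(c1ccccc1)c1ccccc1.[Br-]
Why: Wittig methylenation of the 16-ketone is the standard way to the C16=C17 methylene of gibberellins and tolerates lactone and ester.

Step 27
Reactants: 38 16-methylene methyl ester acetonide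
Product: 39 C7 acid acetonide
Conditions: LiSCH2CH2CH3, HMPA, rt; then dilute HCl to pH 3
Reagents that add atoms: none
Why: SN2 demethylation by thiolate at the O-methyl carbon cleaves the hindered C7 ester without opening the lactone, whose O-alkyl carbon C20 is neopentyl.

Step 28
Reactants: 39 C7 acid acetonide
Product: 40 CNP0332607.1
Conditions: AcOH–H2O (4:1), 50 °C
Reagents that add atoms: none
Why: Mild acid hydrolysis of the acetonide frees the 2β,3β-diol under conditions the exocyclic alkene and the lactone should survive.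

Compound list
1 | (R)-4-benzyl-1,3-oxazolidin-2-one | O=C1N[C@H](Cc2ccccc2)CO1 | starting material
2 | ethyl (2E)-4-chloro-4-oxobut-2-enoate | CCOC(=O)/C=C/C(Cl)=O | starting material
3 | (R)-4-benzyl-3-[(2E)-4-ethoxy-4-oxobut-2-enoyl]-1,3-oxazolidin-2-one | CCOC(=O)/C=C/C(=O)N1C(=O)OC[C@H]1Cc1ccccc1 | intermediate
4 | (2E)-penta-2,4-dien-1-ol | OC/C=C/C=C | starting material
5 | tert-butyl(dimethyl)[(2E)-penta-2,4-dien-1-yloxy]silane | C=C/C=C/CO[Si](C)(C)C(C)(C)C | intermediate
6 | ring A imide: C2=C3 cyclohexene, 4α-CH2OSiMe2t-Bu, 5α-C(=O)-oxazolidinone (5β-H), 10β-CO2Et | CC(C)(C)[Si](C)(C)OC[C@@H]1C=CC[C@@H](C(=O)OCC)[C@@H]1C(=O)N1C(=O)OC[C@H]1Cc1ccccc1 | intermediate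
7 | ring A acid: as 6 with 5α-CO2H | CC(C)(C)[Si](C)(C)OC[C@@H]1C=CC[C@@H](C(=O)OCC)[C@@H]1C(=O)O | intermediate
8 | acid chloride of 7 | CC(C)(C)[Si](C)(C)OC[C@@H]1C=CC[C@@H](C(=O)OCC)[C@@H]1C(=O)Cl | intermediate
9 | diazo ketone: 5α-C(=O)CHN2 | CC(C)(C)[Si](C)(C)OC[C@@H]1C=CC[C@@H](C(=O)OCC)[C@@H]1C(=O)C=[N+]=[N-] | intermediate
10 | ketene: 5α-CH=C=O | CC(C)(C)[Si](C)(C)OC[C@@H]1C=CC[C@@H](C(=O)OCC)[C@@H]1C=C=O | intermediate
11 | homologated acid: 4α-CH2OSiMe2t-Bu, 5α-CH2CO2H (C6, C7), 10β-CO2Et | CC(C)(C)[Si](C)(C)OC[C@@H]1C=CC[C@@H](C(=O)OCC)[C@@H]1CC(=O)O | intermediate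
12 | (2S)-2-[(tert-butyldimethylsilyl)oxy]propanal | C[C@H](O[Si](C)(C)C(C)(C)C)C=O | starting material
13 | aldol adduct (as lithium alkoxide): C10 quaternary, 10α-CO2Et, 10β-CH(OH)CH(OSiMe2t-Bu)CH3 (C9, C11 S, C12), 5α-CH2CO2H | CC(C)(C)[Si](C)(C)OC[C@@H]1C=CC[C@@](C(=O)OCC)(C(O)[C@H](C)O[Si](C)(C)C(C)(C)C)[C@@H]1CC(=O)O | intermediate
14 | tosylate acid: as 13 with C9–OTs | CC(C)(C)[Si](C)(C)OC[C@@H]1C=CC[C@@](C(=O)OCC)(C(OS(=O)(=O)c5ccc(C)cc5)[C@H](C)O[Si](C)(C)C(C)(C)C)[C@@H]1CC(=O)O | intermediate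
15 | hydroxy acid: as 14 with 10α-CH2OH (C20) | CC(C)(C)[Si](C)(C)OC[C@@H]1C=CC[C@@](CO)(C(OS(=O)(=O)c5ccc(C)cc5)[C@H](C)O[Si](C)(C)C(C)(C)C)[C@@H]1CC(=O)O | intermediate
16 | 7,20-lactone: C7(=O)–O–C20 cis-fused at C5–C10, 4α-CH2OSiMe2t-Bu, 10β-CH(OTs)CH(OSiMe2t-Bu)CH3 | CC(C)(C)[Si](C)(C)OC[C@@H]1C=CC[C@@]2(COC(=O)C[C@H]12)C(OS(=O)(=O)c5ccc(C)cc5)[C@H](C)O[Si](C)(C)C(C)(C)C | intermediate
17 | 7,20-lactone C19 alcohol (4α-CH2OH) | OC[C@@H]1C=CC[C@@]2(COC(=O)C[C@H]12)C(OS(=O)(=O)c5ccc(C)cc5)[C@H](C)O[Si](C)(C)C(C)(C)C | intermediate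
18 | 7,20-lactone C19 aldehyde (4α-CHO, 4β-H) | O=C[C@@H]1C=CC[C@@]2(COC(=O)C[C@H]12)C(OS(=O)(=O)c5ccc(C)cc5)[C@H](C)O[Si](C)(C)C(C)(C)C | intermediate
19 | 4β-methyl aldehyde (4α-CHO, 4β-CH3) | O=C[C@]1(C)C=CC[C@@]2(COC(=O)C[C@H]12)C(OS(=O)(=O)c5ccc(C)cc5)[C@H](C)O[Si](C)(C)C(C)(C)C | intermediate
20 | C19 acid (4α-CO2H, 4β-CH3) with 7,20-lactone | OC(=O)[C@]1(C)C=CC[C@@]2(COC(=O)C[C@H]12)C(OS(=O)(=O)c5ccc(C)cc5)[C@H](C)O[Si](C)(C)C(C)(C)C | intermediate
21 | open hydroxy acid: 4α-CO2H, 10α-CH2OH, 5α-CH2CO2Me | OC(=O)[C@]1(C)C=CC[C@@](CO)(C(OS(=O)(=O)c5ccc(C)cc5)[C@H](C)O[Si](C)(C)C(C)(C)C)[C@@H]1CC(=O)OC | intermediate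
22 | 19,20-lactone: C19(=O)–O–C20 bridged lactone, C2=C3, 5α-CH2CO2Me, 10β-CH(OTs)CH(OSiMe2t-Bu)CH3 | C[C@H](O[Si](C)(C)C(C)(C)C)C(OS(=O)(=O)c5ccc(C)cc5)[C@]12COC(=O)[C@](C)(C=CC1)[C@H]2CC(=O)OC | intermediate
23 | 2β,3β-diol of 22 | C[C@H](O[Si](C)(C)C(C)(C)C)C(OS(=O)(=O)c5ccc(C)cc5)[C@]12COC(=O)[C@](C)([C@@H](O)[C@@H](O)C1)[C@H]2CC(=O)OC | intermediate
24 | 2β,3β-acetonide | C[C@H](O[Si](C)(C)C(C)(C)C)C(OS(=O)(=O)c5ccc(C)cc5)[C@]12COC(=O)[C@](C)([C@@H](OC4(C)C)[C@@H](O4)C1)[C@H]2CC(=O)OC | intermediate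
25 | C6 hydroxy ester (C6–OH placed for inversion) | C[C@H](O[Si](C)(C)C(C)(C)C)C(OS(=O)(=O)c5ccc(C)cc5)[C@]12COC(=O)[C@](C)([C@@H](OC4(C)C)[C@@H](O4)C1)[C@H]2[C@H](O)C(=O)OC | intermediate
26 | C6 triflate | C[C@H](O[Si](C)(C)C(C)(C)C)C(OS(=O)(=O)c5ccc(C)cc5)[C@]12COC(=O)[C@](C)([C@@H](OC4(C)C)[C@@H](O4)C1)[C@H]2[C@H](OS(=O)(=O)C(F)(F)F)C(=O)OC | intermediate
27 | sodium cyclopentadienide | [Na+].c1cc[cH-]c1 | starting material
28 | cyclopentadienyl ester: C6 with H, CO2Me and cyclopenta-1,3-dien-1-yl (natural C6), C11–OSiMe2t-Bu | C[C@H](O[Si](C)(C)C(C)(C)C)C(OS(=O)(=O)c5ccc(C)cc5)[C@]12COC(=O)[C@](C)([C@@H](OC4(C)C)[C@@H](O4)C1)[C@H]2[C@@H](C3=CC=CC3)C(=O)OC | intermediate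
29 | C11 alcohol | C[C@H](O)C(OS(=O)(=O)c5ccc(C)cc5)[C@]12COC(=O)[C@](C)([C@@H](OC4(C)C)[C@@H](O4)C1)[C@H]2[C@@H](C3=CC=CC3)C(=O)OC | intermediate
30 | α-tosyloxy methyl ketone, CH3C(=O)CH(OTs) on C10 (cycloaddition precursor) | CC(=O)C(OS(=O)(=O)c5ccc(C)cc5)[C@]12COC(=O)[C@](C)([C@@H](OC4(C)C)[C@@H](O4)C1)[C@H]2[C@@H](C3=CC=CC3)C(=O)OC | intermediate
31 | 2-oxyallyl cation (C9–C11–C12) | C=C([O-])[CH+][C@]12COC(=O)[C@](C)([C@@H](OC4(C)C)[C@@H](O4)C1)[C@H]2[C@@H](C3=CC=CC3)C(=O)OC | intermediate
32 | 11-oxo-15-ene 17-nor pentacycle, C7 methyl ester, 2β,3β-acetonide | C1=C[C@]23C[C@H]1CC(=O)[C@H]2[C@]12COC(=O)[C@](C)([C@@H](OC4(C)C)[C@@H](O4)C1)[C@H]2[C@@H]3C(=O)OC | intermediate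
33 | C11 tosylhydrazone of 32 | C1=C[C@]23C[C@H]1CC(=NNS(=O)(=O)c1ccc(C)cc1)[C@H]2[C@]12COC(=O)[C@](C)([C@@H](OC4(C)C)[C@@H](O4)C1)[C@H]2[C@@H]3C(=O)OC | intermediate
34 | 11-deoxo 15-ene | C1=C[C@]23C[C@H]1CC[C@H]2[C@]12COC(=O)[C@](C)([C@@H](OC4(C)C)[C@@H](O4)C1)[C@H]2[C@@H]3C(=O)OC | intermediate
35 | C16 alkylborane | BC1C[C@]23C[C@H]1CC[C@H]2[C@]12COC(=O)[C@](C)([C@@H](OC4(C)C)[C@@H](O4)C1)[C@H]2[C@@H]3C(=O)OC | intermediate
36 | C16 alcohol | OC1C[C@]23C[C@H]1CC[C@H]2[C@]12COC(=O)[C@](C)([C@@H](OC4(C)C)[C@@H](O4)C1)[C@H]2[C@@H]3C(=O)OC | intermediate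
37 | 16-oxo-17-nor ketone | O=C1C[C@]23C[C@H]1CC[C@H]2[C@]12COC(=O)[C@](C)([C@@H](OC4(C)C)[C@@H](O4)C1)[C@H]2[C@@H]3C(=O)OC | intermediate
38 | 16-methylene methyl ester acetonide | C=C1C[C@]23C[C@H]1CC[C@H]2[C@]12COC(=O)[C@](C)([C@@H](OC4(C)C)[C@@H](O4)C1)[C@H]2[C@@H]3C(=O)OC | intermediate
39 | 16-methylene C7 acid acetonide | C=C1C[C@]23C[C@H]1CC[C@H]2[C@]12COC(=O)[C@](C)([C@@H](OC4(C)C)[C@@H](O4)C1)[C@H]2[C@@H]3C(=O)O | intermediate
40 | CNP0332607.1 (2β,3β-dihydroxy 19,20-lactone 7-acid) | C=C1C[C@]23C[C@H]1CC[C@H]2[C@]12COC(=O)[C@](C)([C@@H](O)[C@@H](O)C1)[C@H]2[C@@H]3C(=O)O | target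

Total step count: 28. Longest linear sequence: 27 steps (steps 1 and 3–28; step 2 is the one-step branch to the diene).

Steps most likely to fail

Step 21. The cation may close through the compact arrangement, which puts C10 equatorial on the new six-membered ring and gives the trans B/C junction (wrong C9), or it may be captured by solvent before reaching the diene. Addition to the other diene face would not be repaired by what follows. The fallback replaces kinetic control at C9 by thermodynamic control. Setting out from 30, the cyclisation is run as before and the 9-epimeric ketone F1 is accepted. F1 is then equilibrated through the C11 enolate (DBU, PhMe, 60 °C) toward the cis B/C junction, since ring B is already trans-fused to ring A, and the route is rejoined at 32.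

Step 18. Substitution at the hindered C6 may be too slow, so that loss of triflic acid or attack of the anion at the ester carbonyl takes over, and proton exchange may erode C6. The fallback builds the diene by condensation instead of displacement. Setting out from 25, periodinane oxidation gives the α-keto ester F2. Condensation of F2 with cyclopentadiene and pyrrolidine in MeOH gives the 6-(methoxycarbonyl)fulvene F3. Conjugate hydride reduction of F3 (LiBH(s-Bu)3, THF, −78 °C, then NH4Cl) gives the cyclopentadienyl ester, which is separated from its C6 epimer, and the route is rejoined at 28.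

Step 16. Facial discrimination on the open-chain enolate may be poor or reversed, the oxidant entering from the C10 flank. The fallback corrects the centre by inversion. Setting out from 24, the hydroxylation is run as before and the C6-epimeric hydroxy ester F4 is separated. Mitsunobu reaction of F4 (PPh3, diisopropyl azodicarboxylate, 4-nitrobenzoic acid, THF) gives the inverted 4-nitrobenzoate F5. Methanolysis of F5 (K2CO3, MeOH, 0 °C) rejoins the route at 25.

Further compounds
F1 | step 21 | 9-epimer of 32 (trans B/C junction) | C1=C[C@]23C[C@H]1CC(=O)[C@@H]2[C@]12COC(=O)[C@](C)([C@@H](OC4(C)C)[C@@H](O4)C1)[C@H]2[C@@H]3C(=O)OC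
F2 | step 18 | α-keto ester (C6 ketone) | C[C@H](O[Si](C)(C)C(C)(C)C)C(OS(=O)(=O)c5ccc(C)cc5)[C@]12COC(=O)[C@](C)([C@@H](OC4(C)C)[C@@H](O4)C1)[C@H]2C(=O)C(=O)OC
F3 | step 18 | 6-(methoxycarbonyl)fulvene (C6=C8) | C[C@H](O[Si](C)(C)C(C)(C)C)C(OS(=O)(=O)c5ccc(C)cc5)[C@]12COC(=O)[C@](C)([C@@H](OC4(C)C)[C@@H](O4)C1)[C@H]2C(=C3C=CC=C3)C(=O)OC
F4 | step 16 | C6 epimer of 25 | C[C@H](O[Si](C)(C)C(C)(C)C)C(OS(=O)(=O)c5ccc(C)cc5)[C@]12COC(=O)[C@](C)([C@@H](OC4(C)C)[C@@H](O4)C1)[C@H]2[C@@H](O)C(=O)OC
F5 | step 16 | C6 4-nitrobenzoate with the configuration of 25 | C[C@H](O[Si](C)(C)C(C)(C)C)C(OS(=O)(=O)c5ccc(C)cc5)[C@]12COC(=O)[C@](C)([C@@H](OC4(C)C)[C@@H](O4)C1)[C@H]2[C@H](OC(=O)c3ccc(cc3)[N+](=O)[O-])C(=O)OC
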